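**Retrosynthetic overview**
1. Target 14 ⇒ ester C–O bond: acylation of the equatorial C2–OH of diol 12 with senecioic acid; the C2–OH comes from a C2 ketone (11) by thermodynamic reduction.
2. C13 vinyl carbinol ⇒ C13–O bond from Sharpless epoxidation of (E)-allylic alcohol 8, then reductive opening of the epoxy iodide (1,3-oxygen transposition); this sets 13S by reagent control.
3. Decalin 7 ⇒ acyclic enone 6 by one catalytic asymmetric enone-initiated bicyclisation: ring A closes first (C4–C5), then ring B (C9–C10); this sets C5, C9, C10.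
4. Enone 6 (C2=O) ⇒ Meyer–Schuster oxygen shift of propargylic alcohol 5 ⇐ bromide 3 + 2-methylbut-3-yn-2-ol 4; 3 ⇐ farnesyl acetate 1.

Assumption: the IDPi enantiomer that gives the (5R,9R,10R) ketone 7 must be identified by experiment (its antipode gives the mirror-image series), and isomerically pure (2E,6E)-farnesyl acetate is bought.

Note: bicyclic compounds use labdane numbering (C2 oxygenated carbon, C4 gem-dimethyl, C5/C10 ring fusion, C8 vinylic-methyl carbon, C9 side-chain carbon, C13 carbinol carbon). All are trans-fused, with H-5 and H-9 anti to the C10 methyl (ent-labdane series).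

**Step 1**
Reactants: 1 (2E,6E)-farnesyl acetate
Product: 2 (2E,6E,10E)-12-hydroxy-3,7,11-trimethyldodeca-2,6,10-trien-1-yl acetate
Conditions: SeO2 (10 mol %), salicylic acid (10 mol %), t-BuOOH (70% aq., 3 equiv), CH2Cl2, 0 °C→rt; stop at partial conversion, recycle 1
Reagents that add atoms: tert-butyl hydroperoxide, CC(C)(C)OO
Why: Catalytic SeO2 allylic oxidation (ene reaction then [2,3]-shift) attacks the (E)-methyl of the terminal, most electron-rich trisubstituted alkene and gives the (E)-allylic alcohol, while the C2=C3 alkene is deactivated by the allylic acetate.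

**Step 2**
Reactants: 2 (2E,6E,10E)-12-hydroxy-3,7,11-trimethyldodeca-2,6,10-trien-1-yl acetate
Product: 3 (2E,6E,10E)-12-bromo-3,7,11-trimethyldodeca-2,6,10-trien-1-yl acetate
Conditions: PBr3 (0.4 equiv), pyridine (cat.), Et2O, −10→0 °C
Reagents that add atoms: phosphorus tribromide, BrP(Br)Br
Why: SN2 bromination of a primary allylic alcohol through its phosphite ester proceeds without allylic transposition or E/Z loss at 0 °C, and the acetate is inert.

**Step 3**
Reactants: 3 (2E,6E,10E)-12-bromo-3,7,11-trimethyldodeca-2,6,10-trien-1-yl acetate; 4 2-methylbut-3-yn-2-ol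
Product: 5 (2E,6E,10E)-15-hydroxy-3,7,11,15-tetramethylhexadeca-2,6,10-trien-13-yn-1-yl acetate
Conditions: CuI (20 mol %), K2CO3 (2 equiv), n-Bu4NI (10 mol %), DMF, rt
Reagents that add atoms: none
Why: Copper-acetylide allylic substitution (Cu-catalysed alkyne–allyl halide coupling) occurs at the unhindered primary carbon (SN2, not SN2′) with retention of the E-alkene, and the free tertiary alcohol and the acetate tolerate the mild base.

**Step 4**
Reactants: 5 (2E,6E,10E)-15-hydroxy-3,7,11,15-tetramethylhexadeca-2,6,10-trien-13-yn-1-yl acetate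
Product: 6 (2E,6E,10E)-3,7,11,15-tetramethyl-13-oxohexadeca-2,6,10,14-tetraen-1-yl acetate
Conditions: ReOCl3(OPPh3)(SMe2) (2 mol %), DME, rt
Reagents that add atoms: none
Why: Oxo-metal-catalysed Meyer–Schuster rearrangement moves the oxygen from C15 to C13 by a [3,3]-shift of the propargyl metallate ester (new C–O bond at the future C2), and the allenol tautomerises to the β,β-dimethyl enone under neutral conditions that leave the skipped alkene unconjugated.

**Step 5**
Reactants: 6 (2E,6E,10E)-3,7,11,15-tetramethyl-13-oxohexadeca-2,6,10,14-tetraen-1-yl acetate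
Product: 7 (5R,9R,10R)-15-acetoxylabda-7,13E-dien-2-one
Conditions: confined BINOL-derived imidodiphosphorimidate (IDPi, N-perfluoroarylsulfonyl core; 5 mol %, enantiomer per assumption), (CF3)3COH/CH2Cl2, −40 °C
Reagents that add atoms: none
Why: Proposed new method: a confined chiral Brønsted acid protonates the most basic site of 6, the enone carbonyl, to give a hydroxyallyl cation in a chiral anion pocket; its tertiary terminus C4 is attacked by the C5=C10 alkene and the C10 cation by the C8=C9 alkene through a chair–chair array (E,E-alkenes give the trans ring fusion and equatorial C9 chain; ring A closes first, then ring B), the C8 cation loses H-7 to the counter-anion (Δ7), the enol ketonises and the allylic acetate deactivates the last alkene so the cascade stops at the bicycle, with catalyst control setting C5, C9 and C10; the closest known reaction types are the IDPi-catalysed proton-initiated polyene cyclisation of homofarnesol-type polyenes, the IDPi-catalysed Nazarov cyclisation of divinyl ketones (enone activation) and racemic Lewis-acid enone-initiated cation–olefin cyclisations.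

**Step 6**
Reactants: 7 (5R,9R,10R)-15-acetoxylabda-7,13E-dien-2-one
Product: 8 (5R,9R,10R)-15-hydroxylabda-7,13E-dien-2-one
Conditions: K2CO3 (0.3 equiv), MeOH, 0 °C→rt
Reagents that add atoms: none
Why: Base-catalysed transesterification (methanolysis) removes the primary allylic acetate, and no stereocentre is α to the ketone, so nothing can epimerise.

**Step 7**
Reactants: 8 (5R,9R,10R)-15-hydroxylabda-7,13E-dien-2-one
Product: 9 (5R,9R,10R,13S,14S)-13,14-epoxy-15-hydroxylabd-7-en-2-one
Conditions: Ti(Oi-Pr)4 (10 mol %), L-(+)-DET (12 mol %), t-BuOOH (2 equiv, isooctane), 4 Å MS, CH2Cl2, −20 °C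
Reagents that add atoms: tert-butyl hydroperoxide, CC(C)(C)OO
Why: Sharpless asymmetric epoxidation delivers oxygen to one face of the allylic alcohol under reagent control (L-(+)-tartrate gives the (S,S)-epoxide with (E)-3-methyl-2-alken-1-ols, as with geraniol), which sets C13 (S) and C14 independently of the remote ring stereocentres, while the isolated Δ7 alkene and the ketone do not react.

**Step 8**
Reactants: 9 (5R,9R,10R,13S,14S)-13,14-epoxy-15-hydroxylabd-7-en-2-one
Product: 11 (5R,9R,10R,13S)-13-hydroxylabda-7,14-dien-2-one, via iodo-epoxide 10 (not isolated)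
Conditions: PPh3, I2, imidazole, THF, 0 °C; then Zn dust, AcOH (3 equiv), 0 °C→rt, same flask
Reagents that add atoms: none
Why: Appel-type iodination of the primary alcohol followed by zinc insertion and β-elimination (reductive opening of a 2,3-epoxy iodide) transposes the oxygen function to C13 and unveils the vinyl group, and because the C13–O bond is never broken 13S is retained.

**Step 9**
Reactants: 11 (5R,9R,10R,13S)-13-hydroxylabda-7,14-dien-2-one
Product: 12 (2R,5R,9R,10R,13S)-labda-7,14-diene-2,13-diol
Conditions: Li (4 equiv), NH3(l)/THF, t-BuOH (2 equiv), −78 °C, 10 min; NH4Cl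
Reagents that add atoms: none
Why: Dissolving-metal ketone reduction gives the thermodynamically favoured equatorial alcohol (2R), because the axial epimer would be syn-diaxial to the C10 methyl and the axial C4 methyl (the same outcome as 11-oxo steroids giving 11α-ols), while isolated alkenes and the tertiary alkoxide are inert.

**Step 10**
Reactants: 12 (2R,5R,9R,10R,13S)-labda-7,14-diene-2,13-diol; 13 3-methylbut-2-enoic acid
Product: 14 (2R,5R,9R,10R,13S)-13-hydroxylabda-7,14-dien-2-yl 3-methylbut-2-enoate
Conditions: DCC (1.2 equiv), DMAP (10 mol %), CH2Cl2, 0 °C→rt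
Reagents that add atoms: none
Why: Steglich esterification acylates the unhindered equatorial secondary alcohol with retention at C2, while the tertiary allylic C13–OH is too hindered to react.

**Compound list**
1 | (2E,6E)-farnesyl acetate | CC(C)=CCC/C(C)=C/CC/C(C)=C/COC(C)=O | starting material
2 | (2E,6E,10E)-12-hydroxy-3,7,11-trimethyldodeca-2,6,10-trien-1-yl acetate | OC/C(C)=C/CC/C(C)=C/CC/C(C)=C/COC(C)=O | intermediate
3 | (2E,6E,10E)-12-bromo-3,7,11-trimethyldodeca-2,6,10-trien-1-yl acetate | BrC/C(C)=C/CC/C(C)=C/CC/C(C)=C/COC(C)=O | intermediate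
4 | 2-methylbut-3-yn-2-ol | CC(C)(O)C#C | starting material
5 | (2E,6E,10E)-15-hydroxy-3,7,11,15-tetramethylhexadeca-2,6,10-trien-13-yn-1-yl acetate | CC(C)(O)C#CC/C(C)=C/CC/C(C)=C/CC/C(C)=C/COC(C)=O | intermediate
6 | (2E,6E,10E)-3,7,11,15-tetramethyl-13-oxohexadeca-2,6,10,14-tetraen-1-yl acetate | CC(C)=CC(=O)C/C(C)=C/CC/C(C)=C/CC/C(C)=C/COC(C)=O | intermediate
7 | (5R,9R,10R)-15-acetoxylabda-7,13E-dien-2-one | CC(=O)OC/C=C(\C)CC[C@@H]1C(C)=CC[C@@H]2C(C)(C)CC(=O)C[C@@]12C | intermediate
8 | (5R,9R,10R)-15-hydroxylabda-7,13E-dien-2-one | OC/C=C(\C)CC[C@@H]1C(C)=CC[C@@H]2C(C)(C)CC(=O)C[C@@]12C | intermediate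
9 | (5R,9R,10R,13S,14S)-13,14-epoxy-15-hydroxylabd-7-en-2-one | OC[C@@H]1O[C@@]1(C)CC[C@@H]2C(C)=CC[C@@H]3C(C)(C)CC(=O)C[C@@]23C | intermediate
10 | (5R,9R,10R,13S,14R)-13,14-epoxy-15-iodolabd-7-en-2-one (iodo-epoxide) | IC[C@@H]1O[C@@]1(C)CC[C@@H]2C(C)=CC[C@@H]3C(C)(C)CC(=O)C[C@@]23C | intermediate
11 | (5R,9R,10R,13S)-13-hydroxylabda-7,14-dien-2-one | C=C[C@@](C)(O)CC[C@@H]1C(C)=CC[C@@H]2C(C)(C)CC(=O)C[C@@]12C | intermediate
12 | (2R,5R,9R,10R,13S)-labda-7,14-diene-2,13-diol | C=C[C@@](C)(O)CC[C@@H]1C(C)=CC[C@@H]2C(C)(C)C[C@@H](O)C[C@@]12C | intermediate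
13 | 3-methylbut-2-enoic acid (senecioic acid) | CC(C)=CC(=O)O | starting material
14 | (2R,5R,9R,10R,13S)-13-hydroxylabda-7,14-dien-2-yl 3-methylbut-2-enoate (CNP0252389.1) | C=C[C@@](C)(O)CC[C@@H]1C(C)=CC[C@@H]2C(C)(C)C[C@@H](OC(=O)C=C(C)C)C[C@@]12C | target

**Totals**
Total step count: 10. Longest linear sequence: 10 steps (1 → 14; 4 and 13 are bought).

**Three steps most likely to fail**

Step 5 (the proposed new bicyclisation). The risks are low enantioselectivity, isomerisation of the skipped alkene into conjugation with the ketone, and mixtures of alkene isomers at the termination. The fallback sets out from 6 and comes back at 7. Enone 6 is cyclised without asymmetric induction using MeAlCl2 in CH2Cl2 at −78 °C (Lewis-acid enone-initiated cation–olefin cyclisation, a known racemic reaction type). This gives 7 as a racemate together with its mirror image, (5S,9S,10S)-15-acetoxylabda-7,13E-dien-2-one F1. The racemate is resolved by preparative chromatography on a chiral stationary phase, and the (5R,9R,10R) antipode 7 re-enters at step 6. This fallback only addresses loss of enantiocontrol; it does not help if the enone-initiated cyclisation itself fails.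

Step 4 (Meyer–Schuster rearrangement on a skipped enyne). The risks are dehydration of the tertiary alcohol and drift of the doubly activated CH2 into a conjugated dienone. The fallback sets out from 3 and comes back at 6. Allylic bromide 3 is coupled with tributyl(2-methylprop-1-en-1-yl)stannane under CO (3 atm) with PdCl2(PPh3)2 in THF at 50 °C (carbonylative Stille coupling of an allyl halide). This gives the allyl vinyl ketone 6 directly, makes no new compound (F0), and bypasses 5.

Step 9 (dissolving-metal reduction next to a vinyl carbinol). The risks are hydrogenolysis of the allylic alcohol or incomplete equatorial selectivity. The fallback sets out from 11 and comes back at 12. Ketone 11 is reduced with NaBH4 in MeOH at 0 °C, which attacks from the unhindered face and gives the axial alcohol (2S,5R,9R,10R,13S)-labda-7,14-diene-2,13-diol F2. F2 is then epimerised under thermodynamic control by reversible hydrogen transfer ((η5-C5Ph5)Ru(CO)2Cl/KOt-Bu, toluene, rt, or Al(Oi-Pr)3/acetone Oppenauer–MPV equilibration) to the equatorial diol 12.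

**Further compounds**
F1 | step 5 | (5S,9S,10S)-15-acetoxylabda-7,13E-dien-2-one (enantiomer of 7) | CC(=O)OC/C=C(\C)CC[C@H]1C(C)=CC[C@H]2C(C)(C)CC(=O)C[C@]12C
F0 | step 4 | none | none
F2 | step 9 | (2S,5R,9R,10R,13S)-labda-7,14-diene-2,13-diol (axial 2-epimer of 12) | C=C[C@@](C)(O)CC[C@@H]1C(C)=CC[C@@H]2C(C)(C)C[C@H](O)C[C@@]12C
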